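**Retrosynthetic overview**
1. The target has a (7R,8S,7'R,8'S)-syringaresinol core, a cis-fused 3,7-dioxabicyclo[3.3.0]octane (ring A = O7, C7, C8, C8', C9'; ring B = O9, C9, C8, C8', C7'). Its two phenol oxygens carry three guaiacylglycerol β-aryl ether units.
2. Enabling feature: C7' bears ring oxygen O9 and an electron-rich trialkoxyphenyl ring, so it is a latent oxocarbenium carbon. Its neighbour C8' is the α-carbon of C9', which is bound to the other ring oxygen O7 and is therefore a latent aldehyde or enol ether. C8'-C7' is thus an aldol-type bond inside the array O9-C7'-C8'-C9'-O7.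
3. Key disconnection C8'-C7': an open-chain (Z)-enol ether alcohol holding three of the five arenes is united with the right-hand aldehyde holding the other two, and ring B closes in that event. Ring A (O7-C9') closes next by epimerisation and lactol formation, and is then deoxygenated.
4. C7-C8 comes from a deconjugative Evans syn-aldol. Each side-chain Cα-Cβ bond comes from an Evans syn-aldol of an aryloxyacetyl imide (threo), followed by Mitsunobu inversion at Cα for the two erythro units. Aryl bromides serve as latent aldehydes.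
5. Order of ring formation: ring B (step 28), then ring A (step 29).

Key step: step 28

Remark on names: lignan numbering is used for the core. S1 and S2 are the left and right syringyl rings, and G1, G2 and G3 are the middle, left-terminal and right-terminal guaiacyl rings. Unit 1 (on S1, aryl G1) is αR,βR (threo), unit 2 (on G1, aryl G2) is αR,βS (erythro), and unit 3 (on S2, aryl G3) is αS,βR (erythro). TBS = tert-butyldimethylsilyl, TIPS = triisopropylsilyl, TES = triethylsilyl.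
Assumption: (E)-4-methoxybut-2-enoic acid, 4-bromo-2-methoxyphenol and 4-bromo-2,6-dimethoxyphenol are taken as commercial.

**Route**

Step 1
Reactants: 1 vanillin
Product: 2 3-methoxy-4-(triisopropylsilyloxy)benzaldehyde
Conditions: i-Pr3SiCl, imidazole, DMF, rt
Reagents that add atoms: triisopropylsilyl chloride CC(C)[Si](Cl)(C(C)C)C(C)C
Why: Phenol silylation gives a bulky aryl silyl ether that should survive the boron aldol, borohydride, brief methanolysis and organolithium steps and fall to fluoride at the end.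

Step 2
Reactants: 3 (R)-4-benzyloxazolidin-2-one; 4 bromoacetyl bromide
Product: 5 (R)-4-benzyl-3-(bromoacetyl)oxazolidin-2-one
Conditions: n-BuLi, THF, -78 °C; then 4, -78 to 0 °C
Reagents that add atoms: none
Why: N-acylation of the lithiated oxazolidinone works because the acyl bromide reacts far faster than the alkyl bromide.

Step 3
Reactants: 5 (R)-bromoacetyl imide; 6 4-bromo-2-methoxyphenol
Product: 7 (R)-4-benzyl-3-[2-(4-bromo-2-methoxyphenoxy)acetyl]oxazolidin-2-one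
Conditions: K2CO3, acetone, rt
Reagents that add atoms: none
Why: Williamson-type SN2 displacement of the activated α-bromo imide by the phenoxide; the aryl bromide is the latent formyl group of ring G1.

Step 4
Reactants: 7 aryloxyacetyl imide; 2 TIPS-vanillin
Product: 8 (R)-4-benzyl-3-[(2R,3S)-2-(4-bromo-2-methoxyphenoxy)-3-hydroxy-3-(3-methoxy-4-triisopropylsilyloxyphenyl)propanoyl]oxazolidin-2-one
Conditions: Bu2BOTf, Et3N, CH2Cl2, -78 to 0 °C; 2, -78 to 0 °C; H2O2, MeOH, pH 7 buffer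
Reagents that add atoms: none
Why: Evans syn-aldol, in which the Z-boron enolate reacts through a Zimmerman-Traxler chair on the face left open by the (R)-benzyl group; this sets both centres of unit 2 in the threo (later αS,βS) sense, as is well precedented for β-O-4 models.

Step 5
Reactants: 8 syn-aldol imide
Product: 9 (1S,2S)-2-(4-bromo-2-methoxyphenoxy)-1-(3-methoxy-4-triisopropylsilyloxyphenyl)propane-1,3-diol (threo)
Conditions: LiBH4, MeOH (1 equiv), THF, 0 °C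
Reagents that add atoms: none
Why: Reductive removal of the auxiliary; the activated imide carbonyl is reduced to the primary alcohol without touching either stereocentre.

Step 6
Reactants: 9 threo diol
Product: 10 (1S,2S)-2-(4-bromo-2-methoxyphenoxy)-3-(tert-butyldimethylsilyloxy)-1-(3-methoxy-4-triisopropylsilyloxyphenyl)propan-1-ol
Conditions: TBSCl (1.05 equiv), imidazole, CH2Cl2, 0 °C
Reagents that add atoms: tert-butyldimethylsilyl chloride CC(C)(C)[Si](C)(C)Cl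
Why: Sterically controlled silylation takes the primary alcohol and leaves the hindered benzylic alcohol free for inversion.

Step 7
Reactants: 10 threo benzylic alcohol
Product: 11 (1R,2S)-2-(4-bromo-2-methoxyphenoxy)-3-(tert-butyldimethylsilyloxy)-1-(3-methoxy-4-triisopropylsilyloxyphenyl)propyl 4-nitrobenzoate (erythro)
Conditions: 4-O2NC6H4CO2H, PPh3, DIAD, toluene, 0 °C to rt
Reagents that add atoms: 4-nitrobenzoic acid O=C(O)c1ccc(cc1)[N+](=O)[O-]
Why: Mitsunobu reaction inverts Cα by SN2 displacement (αS to αR), and the β-aryloxy group disfavours ionisation, as known for threo-to-erythro conversion of β-O-4 models.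

Step 8
Reactants: 11 4-nitrobenzoate
Product: 12 (1R,2S)-2-(4-bromo-2-methoxyphenoxy)-3-(tert-butyldimethylsilyloxy)-1-(3-methoxy-4-triisopropylsilyloxyphenyl)propan-1-ol (erythro)
Conditions: K2CO3 (cat.), MeOH-THF, 0 °C
Reagents that add atoms: none
Why: Transesterification of the activated ester is fast at 0 °C and occurs at the acyl carbon, so Cα and the silyl ethers stay untouched.

Step 9
Reactants: 12 erythro alcohol
Product: 13 bis-TBS ether of unit 2 on 4-bromo-2-methoxyphenyl (αR,βS)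
Conditions: TBSOTf, 2,6-lutidine, CH2Cl2, 0 °C
Reagents that add atoms: tert-butyldimethylsilyl triflate CC(C)(C)[Si](C)(C)OS(=O)(=O)C(F)(F)F
Why: Silyl triflate silylation of a hindered secondary alcohol under buffered conditions leaves no acidic or electrophilic group for the next step.

Step 10
Reactants: 13 aryl bromide
Product: 14 4-{[(1R,2S)-1,3-bis(tert-butyldimethylsilyloxy)-1-(3-methoxy-4-triisopropylsilyloxyphenyl)propan-2-yl]oxy}-3-methoxybenzaldehyde
Conditions: n-BuLi, THF, -78 °C; DMF; H2O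
Reagents that add atoms: N,N-dimethylformamide CN(C)C=O
Why: Bromine-lithium exchange followed by Bouveault formylation; the exchange at -78 °C outruns any deprotonation, and all other groups are ethers.

Step 11
Reactants: 15 (S)-4-benzyloxazolidin-2-one; 4 bromoacetyl bromide
Product: 16 (S)-4-benzyl-3-(bromoacetyl)oxazolidin-2-one
Conditions: n-BuLi, THF, -78 °C; then 4, -78 to 0 °C
Reagents that add atoms: none
Why: N-acylation of the lithiated oxazolidinone, as in step 2.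

Step 12
Reactants: 16 (S)-bromoacetyl imide; 17 4-bromo-2,6-dimethoxyphenol
Product: 18 (S)-4-benzyl-3-[2-(4-bromo-2,6-dimethoxyphenoxy)acetyl]oxazolidin-2-one
Conditions: K2CO3, acetone, rt
Reagents that add atoms: none
Why: Williamson-type SN2 alkylation; this one imide serves twice, for ring S1 (step 13) and for ring S2 (step 21).

Step 13
Reactants: 18 syringyloxyacetyl imide; 14 aldehyde bearing unit 2
Product: 19 syn-aldol imide ((S)-auxiliary; new centres 2S,3R) joining 18 to 14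
Conditions: Bu2BOTf, Et3N, CH2Cl2, -78 to 0 °C; 14, -78 to 0 °C; H2O2, MeOH, pH 7 buffer
Reagents that add atoms: none
Why: Evans syn-aldol under auxiliary control (Zimmerman-Traxler chair, face opposite the (S)-benzyl group) sets the αR,βR threo pair of unit 1; the remote centres of 14 should have no say.

Step 14
Reactants: 19 syn-aldol imide
Product: 20 diol with free unit 1 (αR,βR, threo) between G1 and 4-bromo-2,6-dimethoxyphenyl
Conditions: LiBH4, MeOH (1 equiv), THF, 0 °C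
Reagents that add atoms: none
Why: Reductive removal of the auxiliary, to which silyl ethers and the aryl bromide are inert.

Step 15
Reactants: 20 diol
Product: 21 tetra-TBS mono-TIPS aryl bromide (units 1 and 2 fully silylated)
Conditions: TBSOTf (2.5 equiv), 2,6-lutidine, CH2Cl2, 0 °C
Reagents that add atoms: tert-butyldimethylsilyl triflate CC(C)(C)[Si](C)(C)OS(=O)(=O)C(F)(F)F
Why: Exhaustive silylation of the 1,3-diol with the silyl triflate changes no stereocentre.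

Step 16
Reactants: 21 aryl bromide
Product: 22 left aldehyde (3,5-dimethoxybenzaldehyde whose 4-oxygen carries silylated units 1 and 2)
Conditions: n-BuLi, THF, -78 °C; DMF; H2O
Reagents that add atoms: N,N-dimethylformamide CN(C)C=O
Why: Bromine-lithium exchange and Bouveault formylation, as in step 10.

Step 17
Reactants: 23 (E)-4-methoxybut-2-enoic acid; 3 (R)-4-benzyloxazolidin-2-one
Product: 25 (R)-4-benzyl-3-[(E)-4-methoxybut-2-enoyl]oxazolidin-2-one, via mixed pivalic anhydride 24 (not isolated)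
Conditions: t-BuCOCl, Et3N, THF, -20 °C; then 3, LiCl, rt
Reagents that add atoms: pivaloyl chloride CC(C)(C)C(=O)Cl (only in 24)
Why: Mixed-anhydride N-acylation promoted by LiCl; attack occurs at the less hindered enoyl carbonyl.

Step 18
Reactants: 25 4-methoxycrotonyl imide; 22 left aldehyde
Product: 26 syn-aldol imide (acyl chain 2R,3R = C8,C7) carrying a (Z)-2-methoxyvinyl group on C8
Conditions: Bu2BOTf, Et3N, CH2Cl2, -78 to 0 °C; 22, -78 °C; H2O2, MeOH, pH 7 buffer, 0 °C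
Reagents that add atoms: none
Why: Deconjugative Evans syn-aldol, in which γ-deprotonation gives the boron dienolate; this reacts at its α-carbon through a Zimmerman-Traxler chair opposite the (R)-benzyl group to set C7 (R) and C8, while the alkoxy syn effect in the γ-deprotonation should leave the new C8'=C9' enol ether Z.

Step 19
Reactants: 26 syn-aldol imide
Product: 27 O7-triethylsilyl ether of 26
Conditions: TESOTf, 2,6-lutidine, CH2Cl2, -78 °C
Reagents that add atoms: triethylsilyl triflate CC[Si](CC)(CC)OS(=O)(=O)C(F)(F)F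
Why: Buffered silylation blocks O7 with a group that is bulkier than Me3Si yet can later be removed beside TBS and TIPS, and the lutidine keeps the enol ether from protonation.

Step 20
Reactants: 27 silylated imide
Product: 28 left fragment: (Z)-enol ether alcohol (7R,8S) with O7-TES and free O9-H
Conditions: LiBH4, MeOH (1 equiv), Et2O, 0 °C; chromatography on Et3N-deactivated silica
Reagents that add atoms: none
Why: Reductive removal of the auxiliary turns the imide carbonyl into C9H2OH, and enol ether and silyl ethers are inert to borohydride.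

Step 21
Reactants: 18 syringyloxyacetyl imide; 2 TIPS-vanillin
Product: 29 (S)-4-benzyl-3-[(2S,3R)-2-(4-bromo-2,6-dimethoxyphenoxy)-3-hydroxy-3-(3-methoxy-4-triisopropylsilyloxyphenyl)propanoyl]oxazolidin-2-one
Conditions: Bu2BOTf, Et3N, CH2Cl2, -78 to 0 °C; 2, -78 to 0 °C; H2O2, MeOH, pH 7 buffer
Reagents that add atoms: none
Why: Evans syn-aldol under control of the (S)-auxiliary sets the threo (later αR,βR) pair of unit 3, of which Cβ is final.

Step 22
Reactants: 29 syn-aldol imide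
Product: 30 (1R,2R)-2-(4-bromo-2,6-dimethoxyphenoxy)-1-(3-methoxy-4-triisopropylsilyloxyphenyl)propane-1,3-diol (threo)
Conditions: LiBH4, MeOH (1 equiv), THF, 0 °C
Reagents that add atoms: none
Why: Reductive removal of the auxiliary, as in step 5.

Step 23
Reactants: 30 threo diol
Product: 31 (1R,2R)-2-(4-bromo-2,6-dimethoxyphenoxy)-3-(tert-butyldimethylsilyloxy)-1-(3-methoxy-4-triisopropylsilyloxyphenyl)propan-1-ol
Conditions: TBSCl (1.05 equiv), imidazole, CH2Cl2, 0 °C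
Reagents that add atoms: tert-butyldimethylsilyl chloride CC(C)(C)[Si](C)(C)Cl
Why: Selective silylation of the primary alcohol on steric grounds.

Step 24
Reactants: 31 threo benzylic alcohol
Product: 32 (1S,2R)-2-(4-bromo-2,6-dimethoxyphenoxy)-3-(tert-butyldimethylsilyloxy)-1-(3-methoxy-4-triisopropylsilyloxyphenyl)propyl 4-nitrobenzoate (erythro)
Conditions: 4-O2NC6H4CO2H, PPh3, DIAD, toluene, 0 °C to rt
Reagents that add atoms: 4-nitrobenzoic acid O=C(O)c1ccc(cc1)[N+](=O)[O-]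
Why: Mitsunobu inversion (SN2) turns αR into αS and so gives the erythro unit 3.

Step 25
Reactants: 32 4-nitrobenzoate
Product: 33 (1S,2R)-2-(4-bromo-2,6-dimethoxyphenoxy)-3-(tert-butyldimethylsilyloxy)-1-(3-methoxy-4-triisopropylsilyloxyphenyl)propan-1-ol (erythro)
Conditions: K2CO3 (cat.), MeOH-THF, 0 °C
Reagents that add atoms: none
Why: Transesterification at the acyl carbon retains the configuration at Cα.

Step 26
Reactants: 33 erythro alcohol
Product: 34 bis-TBS ether of unit 3 on 4-bromo-2,6-dimethoxyphenyl (αS,βR)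
Conditions: TBSOTf, 2,6-lutidine, CH2Cl2, 0 °C
Reagents that add atoms: tert-butyldimethylsilyl triflate CC(C)(C)[Si](C)(C)OS(=O)(=O)C(F)(F)F
Why: Silyl triflate silylation of the hindered benzylic alcohol under buffered conditions.

Step 27
Reactants: 34 aryl bromide
Product: 35 right aldehyde: 4-{[(1S,2R)-1,3-bis(tert-butyldimethylsilyloxy)-1-(3-methoxy-4-triisopropylsilyloxyphenyl)propan-2-yl]oxy}-3,5-dimethoxybenzaldehyde
Conditions: n-BuLi, THF, -78 °C; DMF; H2O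
Reagents that add atoms: N,N-dimethylformamide CN(C)C=O
Why: Bromine-lithium exchange and Bouveault formylation, as in step 10.

Step 28
Reactants: 28 left fragment (enol ether alcohol); 35 right aldehyde
Product: 37 2,3-cis-3,4-trans tetrahydrofuran-3-carbaldehyde (7R,8S,7'R,8'S; O7-TES) joining both fragments through ring B, via trimethylsilyl ether 36 (not isolated)
Conditions: 2,6-di-tert-butyl-4-methylpyridine (2.5 equiv), Me3SiOTf (1.1 equiv), CH2Cl2, -78 °C; then 35 and slow addition of Me3SiOTf (1.2 equiv), -78 °C; Et3N, then H2O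
Reagents that add atoms: trimethylsilyl triflate C[Si](C)(C)OS(=O)(=O)C(F)(F)F (only in 36); water O
Why: Me3SiOTf first silylates O9 and then condenses this primary silyl ether with aldehyde 35 (loss of (Me3Si)2O) to the aryl-stabilised (E)-oxocarbenium ion at C7', which is attacked by C8', the nucleophilic carbon of the (Z)-enol ether, and water finally converts the C9' methoxycarbenium ion into the aldehyde. The closest known reaction types are the intramolecular Mukaiyama aldol (Prins-type) closure of 4-oxy-1-alkenyl ethers and carbamates on aromatic aldehydes or their acetals and the Lewis-acid ring contraction of 4,5-dihydro-1,3-dioxepins, both of which give 2-aryltetrahydrofuran-3-carbaldehydes. The one ring closed here, ring B (O9, C7', C8', C8, C9), forms in the 5-(enolexo)-endo-trig mode, which is open to oxocarbenium ions. C8' is set by allylic 1,3-strain of the Z-alkene (H8 in the alkene plane, attack from the face that carries the C9 tether), so the formyl group ends trans to the C7 side chain, and C7' is set by the kinetic synclinal pairing of an E-oxocarbenium ion and a Z-enol ether, which gives the 2,3-cis product, so that ring S2 ends trans to the C7 side chain, as the exo-aryl target demands. An open-chain enol ether is chosen on purpose, because the same 2,3-cis bias on a cyclic 2,3-dihydrofuran nucleophile would place the aryl group endo. The step needs cation formation at O9 only (O7 carries the bulkier Et3Si group), O-capture of the activated aldehyde ahead of intermolecular C-attack (primary Me3Si ether, slow addition of Me3SiOTf at -78 °C) and silence of the six silyl ethers of the side chains (their benzylic cations are destabilised by the β-aryloxy groups, and the hindered pyridine removes acid).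

Step 29
Reactants: 37 cis-aldehyde
Product: 40 cis-fused bicyclic lactol (7R,8S,7'R,8'R; C9'-OH as anomer mixture), via hydroxy aldehyde 38 (not isolated), via epimeric hydroxy aldehyde 39 (not isolated)
Conditions: HF·pyridine, pyridine, THF, 0 °C; aq. NaHCO3; then DBU (0.2 equiv), CH2Cl2, rt
Reagents that add atoms: none
Why: Buffered fluoride removes only the triethylsilyl ether, and DBU then epimerises the enolisable C8' so that the strained 2,3-cis aldehyde passes into the 2,3-trans isomer; this is the only isomer whose formyl group reaches O7, and it is drained as the lactol (5-exo-trig hemiacetal closure of ring A), which sets C8' under thermodynamic control by the cis ring fusion.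

Step 30
Reactants: 40 lactol
Product: 41 fully silylated target (six TBS ethers and two TIPS ethers; core 7R,8S,7'R,8'S)
Conditions: Et3SiH, BF3·OEt2, CH2Cl2, -78 to -40 °C
Reagents that add atoms: none
Why: Ionic reduction of the lactol through the bicyclic C9' oxocarbenium ion, the standard last move of furofuran syntheses; the acetal carbon ionises far more easily than any benzylic ether at this temperature, and no stereocentre is created.

Step 31
Reactants: 41 silylated target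
Product: 42 CNP0316493.1
Conditions: Bu4NF, AcOH, THF, 0 °C to rt
Reagents that add atoms: none
Why: Global fluoride desilylation at silicon, buffered with acetic acid so that the freed 4-hydroxybenzyl alcohols are not exposed to strong base, leaves all ten stereocentres untouched.

**Compound list**
1 | vanillin | COc1cc(C=O)ccc1O | starting material
2 | 3-methoxy-4-(triisopropylsilyloxy)benzaldehyde | COc1cc(C=O)ccc1O[Si](C(C)C)(C(C)C)C(C)C | intermediate
3 | (R)-4-benzyloxazolidin-2-one | O=C1OC[C@@H](Cc2ccccc2)N1 | starting material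
4 | bromoacetyl bromide | O=C(Br)CBr | starting material
5 | (R)-4-benzyl-3-(bromoacetyl)oxazolidin-2-one | O=C(CBr)N1[C@H](Cc2ccccc2)COC1=O | intermediate
6 | 4-bromo-2-methoxyphenol | COc1cc(Br)ccc1O | starting material
7 | (R)-4-benzyl-3-[2-(4-bromo-2-methoxyphenoxy)acetyl]oxazolidin-2-one | COc1cc(Br)ccc1OCC(=O)N2[C@H](Cc3ccccc3)COC2=O | intermediate
8 | syn-aldol imide of unit 2 (2R,3S; (R)-auxiliary) | COc1cc([C@H](O)[C@H](C(=O)N2[C@H](Cc3ccccc3)COC2=O)Oc2ccc(Br)cc2OC)ccc1O[Si](C(C)C)(C(C)C)C(C)C | intermediate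
9 | threo diol of unit 2 (1S,2S) | COc1cc([C@H](O)[C@H](CO)Oc2ccc(Br)cc2OC)ccc1O[Si](C(C)C)(C(C)C)C(C)C | intermediate
10 | threo γ-TBS ether of unit 2 (1S,2S) | COc1cc([C@H](O)[C@H](CO[Si](C)(C)C(C)(C)C)Oc2ccc(Br)cc2OC)ccc1O[Si](C(C)C)(C(C)C)C(C)C | intermediate
11 | erythro 4-nitrobenzoate of unit 2 (1R,2S) | COc1cc([C@@H](OC(=O)c3ccc(cc3)[N+](=O)[O-])[C@H](CO[Si](C)(C)C(C)(C)C)Oc2ccc(Br)cc2OC)ccc1O[Si](C(C)C)(C(C)C)C(C)C | intermediate
12 | erythro alcohol of unit 2 (1R,2S) | COc1cc([C@@H](O)[C@H](CO[Si](C)(C)C(C)(C)C)Oc2ccc(Br)cc2OC)ccc1O[Si](C(C)C)(C(C)C)C(C)C | intermediate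
13 | bis-TBS unit 2 on 4-bromo-2-methoxyphenyl | COc1cc([C@@H](O[Si](C)(C)C(C)(C)C)[C@H](CO[Si](C)(C)C(C)(C)C)Oc2ccc(Br)cc2OC)ccc1O[Si](C(C)C)(C(C)C)C(C)C | intermediate
14 | aldehyde of ring G1 bearing unit 2 | COc1cc([C@@H](O[Si](C)(C)C(C)(C)C)[C@H](CO[Si](C)(C)C(C)(C)C)Oc2ccc(C=O)cc2OC)ccc1O[Si](C(C)C)(C(C)C)C(C)C | intermediate
15 | (S)-4-benzyloxazolidin-2-one | O=C1OC[C@H](Cc2ccccc2)N1 | starting material
16 | (S)-4-benzyl-3-(bromoacetyl)oxazolidin-2-one | O=C(CBr)N1[C@@H](Cc2ccccc2)COC1=O | intermediate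
17 | 4-bromo-2,6-dimethoxyphenol | COc1cc(Br)cc(OC)c1O | starting material
18 | (S)-4-benzyl-3-[2-(4-bromo-2,6-dimethoxyphenoxy)acetyl]oxazolidin-2-one | COc1cc(Br)cc(OC)c1OCC(=O)N2[C@@H](Cc3ccccc3)COC2=O | intermediate
19 | syn-aldol imide of unit 1 (2S,3R; (S)-auxiliary) | COc1cc([C@@H](O[Si](C)(C)C(C)(C)C)[C@H](CO[Si](C)(C)C(C)(C)C)Oc2ccc([C@@H](O)[C@@H](C(=O)N3[C@@H](Cc4ccccc4)COC3=O)Oc3c(OC)cc(Br)cc3OC)cc2OC)ccc1O[Si](C(C)C)(C(C)C)C(C)C | intermediate
20 | diol with free threo unit 1 (αR,βR) | COc1cc([C@@H](O[Si](C)(C)C(C)(C)C)[C@H](CO[Si](C)(C)C(C)(C)C)Oc2ccc([C@@H](O)[C@@H](CO)Oc3c(OC)cc(Br)cc3OC)cc2OC)ccc1O[Si](C(C)C)(C(C)C)C(C)C | intermediate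
21 | silylated units 1 and 2 on 4-bromo-2,6-dimethoxyphenyl | COc1cc([C@@H](O[Si](C)(C)C(C)(C)C)[C@H](CO[Si](C)(C)C(C)(C)C)Oc2ccc([C@@H](O[Si](C)(C)C(C)(C)C)[C@@H](CO[Si](C)(C)C(C)(C)C)Oc3c(OC)cc(Br)cc3OC)cc2OC)ccc1O[Si](C(C)C)(C(C)C)C(C)C | intermediate
22 | left aldehyde (ring S1) | COc1cc([C@@H](O[Si](C)(C)C(C)(C)C)[C@H](CO[Si](C)(C)C(C)(C)C)Oc2ccc([C@@H](O[Si](C)(C)C(C)(C)C)[C@@H](CO[Si](C)(C)C(C)(C)C)Oc3c(OC)cc(C=O)cc3OC)cc2OC)ccc1O[Si](C(C)C)(C(C)C)C(C)C | intermediate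
23 | (E)-4-methoxybut-2-enoic acid | COC/C=C/C(=O)O | starting material
24 | mixed pivalic anhydride of 23 | COC/C=C/C(=O)OC(=O)C(C)(C)C | intermediate
25 | (R)-4-benzyl-3-[(E)-4-methoxybut-2-enoyl]oxazolidin-2-one | COC/C=C/C(=O)N1[C@H](Cc2ccccc2)COC1=O | intermediate
26 | syn-aldol imide (7R; acyl chain 2R,3R) with (Z)-2-methoxyvinyl on C8 | COc1cc([C@@H](O[Si](C)(C)C(C)(C)C)[C@H](CO[Si](C)(C)C(C)(C)C)Oc2ccc([C@@H](O[Si](C)(C)C(C)(C)C)[C@@H](CO[Si](C)(C)C(C)(C)C)Oc3c(OC)cc([C@H](O)[C@H](C(=O)N4[C@H](Cc5ccccc5)COC4=O)/C=C\OC)cc3OC)cc2OC)ccc1O[Si](C(C)C)(C(C)C)C(C)C | intermediate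
27 | O7-TES ether of 26 | COc1cc([C@@H](O[Si](C)(C)C(C)(C)C)[C@H](CO[Si](C)(C)C(C)(C)C)Oc2ccc([C@@H](O[Si](C)(C)C(C)(C)C)[C@@H](CO[Si](C)(C)C(C)(C)C)Oc3c(OC)cc([C@H](O[Si](CC)(CC)CC)[C@H](C(=O)N4[C@H](Cc5ccccc5)COC4=O)/C=C\OC)cc3OC)cc2OC)ccc1O[Si](C(C)C)(C(C)C)C(C)C | intermediate
28 | left fragment: (Z)-enol ether alcohol (7R,8S) | COc1cc([C@@H](O[Si](C)(C)C(C)(C)C)[C@H](CO[Si](C)(C)C(C)(C)C)Oc2ccc([C@@H](O[Si](C)(C)C(C)(C)C)[C@@H](CO[Si](C)(C)C(C)(C)C)Oc3c(OC)cc([C@H](O[Si](CC)(CC)CC)[C@H](CO)/C=C\OC)cc3OC)cc2OC)ccc1O[Si](C(C)C)(C(C)C)C(C)C | intermediate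
29 | syn-aldol imide of unit 3 (2S,3R; (S)-auxiliary) | COc1cc(Br)cc(OC)c1O[C@H](C(=O)N2[C@@H](Cc3ccccc3)COC2=O)[C@H](O)c2ccc(O[Si](C(C)C)(C(C)C)C(C)C)c(OC)c2 | intermediate
30 | threo diol of unit 3 (1R,2R) | COc1cc(Br)cc(OC)c1O[C@H](CO)[C@H](O)c2ccc(O[Si](C(C)C)(C(C)C)C(C)C)c(OC)c2 | intermediate
31 | threo γ-TBS ether of unit 3 (1R,2R) | COc1cc(Br)cc(OC)c1O[C@H](CO[Si](C)(C)C(C)(C)C)[C@H](O)c2ccc(O[Si](C(C)C)(C(C)C)C(C)C)c(OC)c2 | intermediate
32 | erythro 4-nitrobenzoate of unit 3 (1S,2R) | COc1cc(Br)cc(OC)c1O[C@H](CO[Si](C)(C)C(C)(C)C)[C@@H](OC(=O)c3ccc(cc3)[N+](=O)[O-])c2ccc(O[Si](C(C)C)(C(C)C)C(C)C)c(OC)c2 | intermediate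
33 | erythro alcohol of unit 3 (1S,2R) | COc1cc(Br)cc(OC)c1O[C@H](CO[Si](C)(C)C(C)(C)C)[C@@H](O)c2ccc(O[Si](C(C)C)(C(C)C)C(C)C)c(OC)c2 | intermediate
34 | bis-TBS unit 3 on 4-bromo-2,6-dimethoxyphenyl | COc1cc(Br)cc(OC)c1O[C@H](CO[Si](C)(C)C(C)(C)C)[C@@H](O[Si](C)(C)C(C)(C)C)c2ccc(O[Si](C(C)C)(C(C)C)C(C)C)c(OC)c2 | intermediate
35 | right aldehyde (ring S2 bearing unit 3) | COc1cc(C=O)cc(OC)c1O[C@H](CO[Si](C)(C)C(C)(C)C)[C@@H](O[Si](C)(C)C(C)(C)C)c2ccc(O[Si](C(C)C)(C(C)C)C(C)C)c(OC)c2 | intermediate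
36 | O9-trimethylsilyl ether of 28 | COc1cc([C@@H](O[Si](C)(C)C(C)(C)C)[C@H](CO[Si](C)(C)C(C)(C)C)Oc2ccc([C@@H](O[Si](C)(C)C(C)(C)C)[C@@H](CO[Si](C)(C)C(C)(C)C)Oc3c(OC)cc([C@H](O[Si](CC)(CC)CC)[C@H](CO[Si](C)(C)C)/C=C\OC)cc3OC)cc2OC)ccc1O[Si](C(C)C)(C(C)C)C(C)C | intermediate
37 | ring B aldehyde, 2,3-cis-3,4-trans (7R,8S,7'R,8'S), O7-TES | COc1cc([C@@H](O[Si](C)(C)C(C)(C)C)[C@H](CO[Si](C)(C)C(C)(C)C)Oc2ccc([C@@H](O[Si](C)(C)C(C)(C)C)[C@@H](CO[Si](C)(C)C(C)(C)C)Oc3c(OC)cc([C@H](O[Si](CC)(CC)CC)[C@@H]4CO[C@@H](c6cc(OC)c(O[C@H](CO[Si](C)(C)C(C)(C)C)[C@@H](O[Si](C)(C)C(C)(C)C)c7ccc(O[Si](C(C)C)(C(C)C)C(C)C)c(OC)c7)c(OC)c6)[C@H]4C=O)cc3OC)cc2OC)ccc1O[Si](C(C)C)(C(C)C)C(C)C | intermediate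
38 | hydroxy aldehyde (37 without TES) | COc1cc([C@@H](O[Si](C)(C)C(C)(C)C)[C@H](CO[Si](C)(C)C(C)(C)C)Oc2ccc([C@@H](O[Si](C)(C)C(C)(C)C)[C@@H](CO[Si](C)(C)C(C)(C)C)Oc3c(OC)cc([C@H](O)[C@@H]4CO[C@@H](c6cc(OC)c(O[C@H](CO[Si](C)(C)C(C)(C)C)[C@@H](O[Si](C)(C)C(C)(C)C)c7ccc(O[Si](C(C)C)(C(C)C)C(C)C)c(OC)c7)c(OC)c6)[C@H]4C=O)cc3OC)cc2OC)ccc1O[Si](C(C)C)(C(C)C)C(C)C | intermediate
39 | C8' epimer of 38 (2,3-trans-3,4-cis) | COc1cc([C@@H](O[Si](C)(C)C(C)(C)C)[C@H](CO[Si](C)(C)C(C)(C)C)Oc2ccc([C@@H](O[Si](C)(C)C(C)(C)C)[C@@H](CO[Si](C)(C)C(C)(C)C)Oc3c(OC)cc([C@H](O)[C@@H]4CO[C@@H](c6cc(OC)c(O[C@H](CO[Si](C)(C)C(C)(C)C)[C@@H](O[Si](C)(C)C(C)(C)C)c7ccc(O[Si](C(C)C)(C(C)C)C(C)C)c(OC)c7)c(OC)c6)[C@@H]4C=O)cc3OC)cc2OC)ccc1O[Si](C(C)C)(C(C)C)C(C)C | intermediate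
40 | bicyclic lactol (C9'-OH, anomers) | COc1cc([C@@H](O[Si](C)(C)C(C)(C)C)[C@H](CO[Si](C)(C)C(C)(C)C)Oc2ccc([C@@H](O[Si](C)(C)C(C)(C)C)[C@@H](CO[Si](C)(C)C(C)(C)C)Oc3c(OC)cc([C@@H]4OC(O)[C@@H]5[C@H]4CO[C@H]5c6cc(OC)c(O[C@H](CO[Si](C)(C)C(C)(C)C)[C@@H](O[Si](C)(C)C(C)(C)C)c7ccc(O[Si](C(C)C)(C(C)C)C(C)C)c(OC)c7)c(OC)c6)cc3OC)cc2OC)ccc1O[Si](C(C)C)(C(C)C)C(C)C | intermediate
41 | fully silylated target | COc1cc([C@@H](O[Si](C)(C)C(C)(C)C)[C@H](CO[Si](C)(C)C(C)(C)C)Oc2ccc([C@@H](O[Si](C)(C)C(C)(C)C)[C@@H](CO[Si](C)(C)C(C)(C)C)Oc3c(OC)cc([C@@H]4OC[C@@H]5[C@H]4CO[C@H]5c6cc(OC)c(O[C@H](CO[Si](C)(C)C(C)(C)C)[C@@H](O[Si](C)(C)C(C)(C)C)c7ccc(O[Si](C(C)C)(C(C)C)C(C)C)c(OC)c7)c(OC)c6)cc3OC)cc2OC)ccc1O[Si](C(C)C)(C(C)C)C(C)C | intermediate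
42 | CNP0316493.1 | COc1cc([C@@H](O)[C@H](CO)Oc2ccc([C@@H](O)[C@@H](CO)Oc3c(OC)cc([C@@H]4OC[C@@H]5[C@H]4CO[C@H]5c4cc(OC)c(O[C@H](CO)[C@@H](O)c5ccc(O)c(OC)c5)c(OC)c4)cc3OC)cc2OC)ccc1O | target

**Step count**
- Total step count: 31.
- Longest linear sequence: 20 steps (2, 3, 4, 5, 6, 7, 8, 9, 10, 13, 14, 15, 16, 18, 19, 20, 28, 29, 30, 31).

**Steps most likely to fail**

Step 28.
- What may go wrong: the enol ether may attack the activated aldehyde intermolecularly before the cation forms on O9. The O7 silyl ether may take part and close a 1,3-dioxane. The 2,3-cis facial preference at C7' may erode.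
- Fallback: it sets out from 35 and 28 and comes back at 37.
- Aldehyde 35 is oxidised (Pinnick conditions: NaClO2, NaH2PO4, 2-methylbut-2-ene) to the benzoic acid F1, which is esterified with alcohol 28 (EDC, DMAP) to the aroyl ester F2.
- Reduction with i-Bu2AlH at -78 °C, with trapping of the aluminium hemiacetal by Ac2O, pyridine and DMAP (reductive acetylation), gives the α-acetoxy ether F3.
- Ionisation of F3 (BF3·OEt2 or Me3SiOTf, hindered pyridine, -78 °C) can place the cation on O9 only and needs no free aldehyde, so the same closure and aqueous quench should lead to 37.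

Step 18.
- What may go wrong: the dienolate may react at its γ-carbon. The enol ether geometry may erode. The γ-hydroxy enol ether may cyclise during work-up.
- Fallback: it sets out from 3 and 22 and comes back at 37.
- Oxazolidinone 3 is acylated with pent-4-enoyl chloride (n-BuLi) to the pent-4-enoyl imide F4, whose ordinary Evans syn-aldol with 22 gives the syn-aldol adduct F5. TESOTf and 2,6-lutidine give the triethylsilyl ether F6.
- Lemieux-Johnson cleavage (OsO4 cat., NaIO4, 2,6-lutidine) gives the aldehyde F7, and TBSOTf with Et3N gives the (Z)-silyl enol ether F8.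
- LiBH4 then gives the alcohol F9, which takes the place of 28 in step 28 and, after loss of its silyl group, gives 37.

Step 29.
- What may go wrong: primary TBS groups may be lost along with the triethylsilyl group. Epimerisation at C8' may be slow or incomplete, so that the lactol is not drained.
- Fallback: it sets out from 37 and comes back at 40, and moves the epimerisation to the acid level.
- Pinnick oxidation gives the carboxylic acid F10, and HF·pyridine gives the hydroxy acid F11.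
- Yamaguchi activation (2,4,6-trichlorobenzoyl chloride, Et3N, DMAP) makes the α-carbon readily enolisable. Only the C8' epimer can lactonise, which gives the bicyclic lactone F12, and i-Bu2AlH at -78 °C reduces it to lactol 40.

Further compounds
F1 | step 28 | benzoic acid | COc1cc(C(=O)O)cc(OC)c1O[C@H](CO[Si](C)(C)C(C)(C)C)[C@@H](O[Si](C)(C)C(C)(C)C)c2ccc(O[Si](C(C)C)(C(C)C)C(C)C)c(OC)c2
F2 | step 28 | aroyl ester | COc1cc([C@@H](O[Si](C)(C)C(C)(C)C)[C@H](CO[Si](C)(C)C(C)(C)C)Oc2ccc([C@@H](O[Si](C)(C)C(C)(C)C)[C@@H](CO[Si](C)(C)C(C)(C)C)Oc3c(OC)cc([C@H](O[Si](CC)(CC)CC)[C@H](COC(=O)c6cc(OC)c(O[C@H](CO[Si](C)(C)C(C)(C)C)[C@@H](O[Si](C)(C)C(C)(C)C)c7ccc(O[Si](C(C)C)(C(C)C)C(C)C)c(OC)c7)c(OC)c6)/C=C\OC)cc3OC)cc2OC)ccc1O[Si](C(C)C)(C(C)C)C(C)C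
F3 | step 28 | α-acetoxy ether | COc1cc([C@@H](O[Si](C)(C)C(C)(C)C)[C@H](CO[Si](C)(C)C(C)(C)C)Oc2ccc([C@@H](O[Si](C)(C)C(C)(C)C)[C@@H](CO[Si](C)(C)C(C)(C)C)Oc3c(OC)cc([C@H](O[Si](CC)(CC)CC)[C@H](COC(OC(C)=O)c6cc(OC)c(O[C@H](CO[Si](C)(C)C(C)(C)C)[C@@H](O[Si](C)(C)C(C)(C)C)c7ccc(O[Si](C(C)C)(C(C)C)C(C)C)c(OC)c7)c(OC)c6)/C=C\OC)cc3OC)cc2OC)ccc1O[Si](C(C)C)(C(C)C)C(C)C
F4 | step 18 | pent-4-enoyl imide | C=CCCC(=O)N1[C@H](Cc2ccccc2)COC1=O
F5 | step 18 | syn-aldol adduct | COc1cc([C@@H](O[Si](C)(C)C(C)(C)C)[C@H](CO[Si](C)(C)C(C)(C)C)Oc2ccc([C@@H](O[Si](C)(C)C(C)(C)C)[C@@H](CO[Si](C)(C)C(C)(C)C)Oc3c(OC)cc([C@H](O)[C@H](C(=O)N4[C@H](Cc5ccccc5)COC4=O)CC=C)cc3OC)cc2OC)ccc1O[Si](C(C)C)(C(C)C)C(C)C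
F6 | step 18 | triethylsilyl ether | COc1cc([C@@H](O[Si](C)(C)C(C)(C)C)[C@H](CO[Si](C)(C)C(C)(C)C)Oc2ccc([C@@H](O[Si](C)(C)C(C)(C)C)[C@@H](CO[Si](C)(C)C(C)(C)C)Oc3c(OC)cc([C@H](O[Si](CC)(CC)CC)[C@H](C(=O)N4[C@H](Cc5ccccc5)COC4=O)CC=C)cc3OC)cc2OC)ccc1O[Si](C(C)C)(C(C)C)C(C)C
F7 | step 18 | aldehyde | COc1cc([C@@H](O[Si](C)(C)C(C)(C)C)[C@H](CO[Si](C)(C)C(C)(C)C)Oc2ccc([C@@H](O[Si](C)(C)C(C)(C)C)[C@@H](CO[Si](C)(C)C(C)(C)C)Oc3c(OC)cc([C@H](O[Si](CC)(CC)CC)[C@H](C(=O)N4[C@H](Cc5ccccc5)COC4=O)CC=O)cc3OC)cc2OC)ccc1O[Si](C(C)C)(C(C)C)C(C)C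
F8 | step 18 | (Z)-silyl enol ether | COc1cc([C@@H](O[Si](C)(C)C(C)(C)C)[C@H](CO[Si](C)(C)C(C)(C)C)Oc2ccc([C@@H](O[Si](C)(C)C(C)(C)C)[C@@H](CO[Si](C)(C)C(C)(C)C)Oc3c(OC)cc([C@H](O[Si](CC)(CC)CC)[C@H](C(=O)N4[C@H](Cc5ccccc5)COC4=O)/C=C\O[Si](C)(C)C(C)(C)C)cc3OC)cc2OC)ccc1O[Si](C(C)C)(C(C)C)C(C)C
F9 | step 18 | alcohol | COc1cc([C@@H](O[Si](C)(C)C(C)(C)C)[C@H](CO[Si](C)(C)C(C)(C)C)Oc2ccc([C@@H](O[Si](C)(C)C(C)(C)C)[C@@H](CO[Si](C)(C)C(C)(C)C)Oc3c(OC)cc([C@H](O[Si](CC)(CC)CC)[C@H](CO)/C=C\O[Si](C)(C)C(C)(C)C)cc3OC)cc2OC)ccc1O[Si](C(C)C)(C(C)C)C(C)C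
F10 | step 29 | carboxylic acid | COc1cc([C@@H](O[Si](C)(C)C(C)(C)C)[C@H](CO[Si](C)(C)C(C)(C)C)Oc2ccc([C@@H](O[Si](C)(C)C(C)(C)C)[C@@H](CO[Si](C)(C)C(C)(C)C)Oc3c(OC)cc([C@H](O[Si](CC)(CC)CC)[C@@H]4CO[C@@H](c6cc(OC)c(O[C@H](CO[Si](C)(C)C(C)(C)C)[C@@H](O[Si](C)(C)C(C)(C)C)c7ccc(O[Si](C(C)C)(C(C)C)C(C)C)c(OC)c7)c(OC)c6)[C@H]4C(=O)O)cc3OC)cc2OC)ccc1O[Si](C(C)C)(C(C)C)C(C)C
F11 | step 29 | hydroxy acid | COc1cc([C@@H](O[Si](C)(C)C(C)(C)C)[C@H](CO[Si](C)(C)C(C)(C)C)Oc2ccc([C@@H](O[Si](C)(C)C(C)(C)C)[C@@H](CO[Si](C)(C)C(C)(C)C)Oc3c(OC)cc([C@H](O)[C@@H]4CO[C@@H](c6cc(OC)c(O[C@H](CO[Si](C)(C)C(C)(C)C)[C@@H](O[Si](C)(C)C(C)(C)C)c7ccc(O[Si](C(C)C)(C(C)C)C(C)C)c(OC)c7)c(OC)c6)[C@H]4C(=O)O)cc3OC)cc2OC)ccc1O[Si](C(C)C)(C(C)C)C(C)C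
F12 | step 29 | bicyclic lactone | COc1cc([C@@H](O[Si](C)(C)C(C)(C)C)[C@H](CO[Si](C)(C)C(C)(C)C)Oc2ccc([C@@H](O[Si](C)(C)C(C)(C)C)[C@@H](CO[Si](C)(C)C(C)(C)C)Oc3c(OC)cc([C@@H]4OC(=O)[C@@H]5[C@H]4CO[C@H]5c6cc(OC)c(O[C@H](CO[Si](C)(C)C(C)(C)C)[C@@H](O[Si](C)(C)C(C)(C)C)c7ccc(O[Si](C(C)C)(C(C)C)C(C)C)c(OC)c7)c(OC)c6)cc3OC)cc2OC)ccc1O[Si](C(C)C)(C(C)C)C(C)C
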